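A small charge of starting material, 0.011 M, meets coupling partner at 0.0440 M and turns into open intermediate, and the open intermediate then passes on to side product or target. We ask how much open intermediate stands after 2.0 h at each temperature.

| flask | starting material | fresh partner | coupling partner | protic impurity | temperature | remark | time |
|---|---|---|---|---|---|---|---|
| Saturday's | 0.011 M | 0.022 M | 0.044 M | 0.55 mM | 50 °C | run made earlier |  |
| Friday's | 0.011 M | 0.022 M | 0.044 M | 0.83 mM | 83 °C | run made earlier |  |
| Wednesday's | 0.022 M | 0.022 M | 0.044 M | 1.1 mM | 50 °C | run made earlier |  |
| cedar | 0.011 M | 0.0220 M | 0.0440 M | 1.10 mM | 55 °C |  | 2.0 h |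
| larch | 0.011 M | 0.0220 M | 0.0440 M | 1.10 mM | 35 °C |  | 2.0 h |
| ash | 0.011 M | 0.0220 M | 0.0440 M | 1.10 mM | 75 °C |  | 2.0 h |
| oak | 0.011 M | 0.0220 M | 0.0440 M | 1.10 mM | 95 °C |  | 2.0 h |

| run | time / min | open intermediate / % | target / % |
|---|---|---|---|
| Saturday's | 15.0 | 31 | 0 |
| Saturday's | 30.0 | 20 | 7 |
| Saturday's | 40.0 | 10 | 5 |
| Saturday's | 60.0 | 5 | 8 |
| Saturday's | 80.0 | 3 | 9 |
| Friday's | 1.50 | 13 | 0 |
| Friday's | 2.50 | 8 | 2 |
| Friday's | 5.00 | 5 | 3 |
| Friday's | 10.0 | 0 | 0 |
| Friday's | 20.0 | 0 | 3 |
| Wednesday's | 6.00 | 23 | 3 |
| Wednesday's | 20.0 | 27 | 5 |
| Wednesday's | 30.0 | 13 | 7 |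
| Wednesday's | 50.0 | 9 | 5 |
| Wednesday's | 80.0 | 2 | 8 |

(standard deviation of a reading: 2 percentage points)

- what may be going on: coupling partner + fresh partner -> second intermediate; open intermediate + second intermediate <-> target; 2 second intermediate -> homo product; open intermediate -> side product; fresh partner + protic impurity -> quenched reagent; starting material + coupling partner -> open intermediate

- the flask that comes out highest in amount of open intermediate, in percent of the starting material charged, or "all alike" when all lie within 1.5 percentage points (cedar / larch / ash / oak / all alike)
- open intermediate at the end, in percent of the starting material charged, cedar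
- open intermediate at the end, in percent of the starting material charged, larch
- open intermediate at the end, in percent of the starting material charged, ash
- open intermediate at the end, in percent of the starting material charged, oak

In the end the open intermediate goes, so we ask how far along that road the time reaches. Saturday's tail, 20% falling to 3%, reads 0.0379 /min, and Friday's, 13% falling to 5%, reads 0.273 /min; an Arrhenius line through these two scattered readings gives 0.0135 /min at 35 °C. So larch has a lifetime count, the slow constant of the chain times the time, of 1.61. If both steps of the chain ran on that clock, larch would keep 20.0% of its starting material and hold the fraction N·exp(−N) of the charge as open intermediate, which is 32.2%. The same line gives cedar a count of 6.30, which leaves 1.16%, so we name larch.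

The forecast also names larch, with 0.4%, 14%, 0.1% and 0.1% for cedar, larch, ash and oak. It parts from us on the clock: it holds that at 35 °C “both constants are about 0.024/min”, a count of 2.9.

The flasks give larch as highest, with 0.268%, 24.2%, 0.00779% and 0%, so the forecast stands on the order and the hot flasks and lies 10 percentage points low on larch.

    coupling partner + fresh partner → second intermediate (k = 15.0 /M/h, Ea = 48.0 kJ/mol)
    open intermediate + second intermediate ⇌ target (K = 690 /M, k = 32.0 /M/h, Ea = 49.0 kJ/mol, ΔH = 2.00 kJ/mol)
    2 second intermediate → homo product (k = 11.0 /M/h, Ea = 79.0 kJ/mol)
    open intermediate → side product (k = 0.750 /h, Ea = 95.0 kJ/mol)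
    fresh partner + protic impurity → quenched reagent (k = 4000 /M/h, Ea = 42.0 kJ/mol)
    starting material + coupling partner → open intermediate (k = 26.0 /M/h, Ea = 67.0 kJ/mol)
    (constants at 35 °C)

Larch keeps 21% of its starting material, a count of 1.56, and the loss step over the same time counts 1.50, so both steps of larch stand near our 1.61, not 2.9. Taking the loss to side product away lifts larch from 24.2% to 58.9%, which is a part of the answer there, and it lifts oak from 0% to 64.0%, so that step is the main reason for the low end of oak.

In the neighbour flask, larch with 0.044 M of starting material, the unchanged count gives 20.0% of starting material and 32.2% of open intermediate. The computed neighbour flask holds 38.1% and 19.5%, with coupling partner charged at 1.00 equiv and down to 17.8% of its charge, so there the count no longer serves.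

Readings and results were generated by integration for an exercise; noise was put on by code.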